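**Strategy.** The route rests on cutting the N1–C2 and C3–C3a bonds of indole A (the 6-methoxyindole). C2 of this ring carries only hydrogen and C3 carries the crowded tetramethoxy ring C. The C2=C3 unit is therefore brought in as an aryl alkyne capped with SiEt3, which stands in for the C2 hydrogen. A Larock heteroannulation of 2-iodo-5-methoxyaniline with this alkyne builds the pyrrole ring of indole A in one operation and spares a second biaryl coupling at the doubly ortho-substituted ring C carbon. The alkyne precursor already holds ring C and the N-tosyl, O-benzyl indole B. It is assembled by mono-Suzuki coupling of a symmetric dibromide and then Sonogashira coupling.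

Key step: step 6

Remark on the chemistry: in step 7 the C2–Si bond is assumed to cleave before the N–S bond; the opposite order would converge on the same product 13.

Design notes:
- The aniline is used with a free NH2, so indole A emerges as N–H and needs no deprotection.
- The valuable alkyne is the limiting partner in the key step.
- The tosyl group on indole B is stable to carbonate in DMF and leaves together with the silyl placeholder under fluoride, so only two steps follow the key step.

**Step 1**
Reactants: 1 5-benzyloxyindole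
Product: 3 5-benzyloxy-3-iodo-1-tosylindole, via 5-benzyloxy-3-iodoindole 2 (not isolated)
Conditions: KOH (4 equiv), I2 (1.05 equiv), DMF, rt; then TsCl (1.5 equiv), 0 °C → rt
Reagents that add atoms: iodine, II; p-toluenesulfonyl chloride, Cc1ccc(cc1)S(Cl)(=O)=O
Why: Electrophilic aromatic iodination of the indolyl anion occurs only at its most nucleophilic carbon C3, and N-sulfonylation in the same pot protects the light-sensitive 3-iodoindole before isolation.

**Step 2**
Reactants: 3 5-benzyloxy-3-iodo-1-tosylindole
Product: 4 5-benzyloxy-3-(4,4,5,5-tetramethyl-1,3,2-dioxaborolan-2-yl)-1-tosylindole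
Conditions: B2pin2 (1.2 equiv), PdCl2(dppf) (5 mol %), KOAc (3 equiv), dioxane, 85 °C
Reagents that add atoms: bis(pinacolato)diboron, CC1(C)OB(OC1(C)C)B1OC(C)(C)C(C)(C)O1
Why: Miyaura borylation, in which zerovalent palladium inserts into the C3–I bond and the acetate complex transmetalates with the diboron; the weak base KOAc should leave the tosyl and benzyl groups untouched and suppress biaryl homocoupling.

**Step 3**
Reactants: 5 1,2,4,5-tetramethoxybenzene
Product: 6 1,4-dibromo-2,3,5,6-tetramethoxybenzene
Conditions: Br2 (2.2 equiv), CH2Cl2, 0 °C → rt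
Reagents that add atoms: bromine, BrBr
Why: Electrophilic aromatic bromination; the only two open positions are para to each other and each is activated by two ortho methoxy groups, so no regiochemical question arises, and anhydrous conditions avoid oxidation to the quinone.

**Step 4**
Reactants: 6 1,4-dibromo-2,3,5,6-tetramethoxybenzene (threefold excess); 4 5-benzyloxy-3-(4,4,5,5-tetramethyl-1,3,2-dioxaborolan-2-yl)-1-tosylindole
Product: 7 5-benzyloxy-3-(4-bromo-2,3,5,6-tetramethoxyphenyl)-1-tosylindole
Conditions: Pd(OAc)2 (5 mol %), SPhos (10 mol %), K3PO4 (3 equiv), toluene/H2O (10:1), 90 °C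
Reagents that add atoms: none
Why: Suzuki–Miyaura coupling with a dialkylbiarylphosphine suited to electron-rich bromides bearing two ortho substituents; the excess of recoverable symmetric dibromide should hold the reaction at single coupling, and the N-tosyl group slows protodeboronation of the indol-3-yl boronate.

**Step 5**
Reactants: 7 5-benzyloxy-3-(4-bromo-2,3,5,6-tetramethoxyphenyl)-1-tosylindole; 8 triethylsilylacetylene (2 equiv)
Product: 9 5-benzyloxy-3-[2,3,5,6-tetramethoxy-4-(triethylsilylethynyl)phenyl]-1-tosylindole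
Conditions: Pd(PhCN)2Cl2 (5 mol %), P(t-Bu)3·HBF4 (10 mol %), CuI (5 mol %), i-Pr2NH, dioxane, 60 °C
Reagents that add atoms: none
Why: Sonogashira coupling; the bulky, electron-rich P(t-Bu)3 should let palladium insert into the hindered, electron-rich C–Br bond at moderate temperature, and the amine base leaves the tosyl group and the alkynyl C–Si bond intact.

**Step 6**
Reactants: 9 5-benzyloxy-3-[2,3,5,6-tetramethoxy-4-(triethylsilylethynyl)phenyl]-1-tosylindole; 10 2-iodo-5-methoxyaniline (1.5 equiv)
Product: 11 5-benzyloxy-3-[2,3,5,6-tetramethoxy-4-(6-methoxy-2-triethylsilyl-1H-indol-3-yl)phenyl]-1-tosylindole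
Conditions: Pd(OAc)2 (10 mol %), LiCl (1 equiv), Na2CO3 (3 equiv), DMF, 100 °C
Reagents that add atoms: none
Why: Pd(OAc)2 is reduced in situ to zerovalent palladium, which inserts into the C–I bond of 10; the arylpalladium iodide then adds syn across the alkyne of 9, the aryl group bonding to the carbon that carries ring C (future C3) and palladium to the silicon-bearing carbon (future C2). Coordination and carbonate-assisted deprotonation of the neighbouring NH2 give a six-membered azapalladacycle, and C–N reductive elimination closes the five-membered pyrrole ring at N1–C2 after C3–C3a is already in place, a formal [3+2] annulation of the C3a–C7a–N unit onto the two alkyne carbons. The closest known reaction type is the Larock indole synthesis of 2-iodoanilines with aryl or alkyl silyl alkynes, which delivers 2-silylindoles. No stereocentre is formed. The selectivity needed is regiochemical (silicon at C2, ring C at C3) and should be secured by the SiEt3 group, whose bulk and stabilisation of an adjacent C–Pd bond place palladium on its carbon, a preference known to override that of an aryl substituent. Chemoselectivity is not at stake because 9 holds no other carbon–halogen bond, and chloride from LiCl keeps the ligand-free catalyst active.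

**Step 7**
Reactants: 11 5-benzyloxy-3-[2,3,5,6-tetramethoxy-4-(6-methoxy-2-triethylsilyl-1H-indol-3-yl)phenyl]-1-tosylindole
Product: 13 5-benzyloxy-3-[2,3,5,6-tetramethoxy-4-(6-methoxy-1H-indol-3-yl)phenyl]-1H-indole, via C2-desilylated N-tosyl bis-indole 12 (not isolated)
Conditions: TBAF (1 M in THF, 6 equiv), THF, rt → 65 °C
Reagents that add atoms: none
Why: Fluoride-mediated protodesilylation of the indol-2-yl silane (silicate formation, protonation by the water of commercial TBAF) is followed on warming by fluoride attack at sulfur, a known cleavage of N-sulfonyl indoles; the benzyl and methyl ethers are inert to fluoride.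

**Step 8**
Reactants: 13 5-benzyloxy-3-[2,3,5,6-tetramethoxy-4-(6-methoxy-1H-indol-3-yl)phenyl]-1H-indole
Product: 14 3-[2,3,5,6-tetramethoxy-4-(6-methoxy-1H-indol-3-yl)phenyl]-1H-indol-5-ol (target CNP0234672.0)
Conditions: H2 (1 atm), 10% Pd/C, EtOAc/MeOH, rt
Reagents that add atoms: none
Why: Catalytic hydrogenolysis of the benzyl aryl ether; at one atmosphere and room temperature the indole rings and methyl ethers should not be reduced, and the neutral conditions suit the oxidation-prone 5-hydroxyindole, which is why it is unveiled last.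

**Compound list**
1 | 5-benzyloxyindole | c1ccc(COc2ccc3[nH]ccc3c2)cc1 | starting material
2 | 5-benzyloxy-3-iodo-1H-indole | Ic1c[nH]c2ccc(OCc3ccccc3)cc12 | intermediate (not isolated)
3 | 5-benzyloxy-3-iodo-1-tosylindole | Cc1ccc(cc1)S(=O)(=O)n1cc(I)c2cc(OCc3ccccc3)ccc12 | intermediate
4 | 5-benzyloxy-3-(4,4,5,5-tetramethyl-1,3,2-dioxaborolan-2-yl)-1-tosylindole | Cc1ccc(cc1)S(=O)(=O)n1cc(B2OC(C)(C)C(C)(C)O2)c2cc(OCc3ccccc3)ccc12 | intermediate
5 | 1,2,4,5-tetramethoxybenzene | COc1cc(OC)c(OC)cc1OC | starting material
6 | 1,4-dibromo-2,3,5,6-tetramethoxybenzene | COc1c(Br)c(OC)c(OC)c(Br)c1OC | intermediate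
7 | 5-benzyloxy-3-(4-bromo-2,3,5,6-tetramethoxyphenyl)-1-tosylindole | COc1c(Br)c(OC)c(OC)c(c1OC)-c1cn(S(=O)(=O)c2ccc(C)cc2)c2ccc(OCc3ccccc3)cc12 | intermediate
8 | triethylsilylacetylene | CC[Si](CC)(CC)C#C | starting material
9 | 5-benzyloxy-3-[2,3,5,6-tetramethoxy-4-(triethylsilylethynyl)phenyl]-1-tosylindole | CC[Si](CC)(CC)C#Cc1c(OC)c(OC)c(-c2cn(S(=O)(=O)c3ccc(C)cc3)c3ccc(OCc4ccccc4)cc23)c(OC)c1OC | intermediate (key-step precursor)
10 | 2-iodo-5-methoxyaniline | COc1ccc(I)c(N)c1 | starting material
11 | 5-benzyloxy-3-[2,3,5,6-tetramethoxy-4-(6-methoxy-2-triethylsilyl-1H-indol-3-yl)phenyl]-1-tosylindole | COc1ccc2c(c1)[nH]c([Si](CC)(CC)CC)c2-c1c(OC)c(OC)c(-c2cn(S(=O)(=O)c3ccc(C)cc3)c3ccc(OCc4ccccc4)cc23)c(OC)c1OC | intermediate (key-step product)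
12 | 5-benzyloxy-3-[2,3,5,6-tetramethoxy-4-(6-methoxy-1H-indol-3-yl)phenyl]-1-tosylindole | COc1ccc2c(c1)[nH]cc2-c1c(OC)c(OC)c(-c2cn(S(=O)(=O)c3ccc(C)cc3)c3ccc(OCc4ccccc4)cc23)c(OC)c1OC | intermediate (not isolated)
13 | 5-benzyloxy-3-[2,3,5,6-tetramethoxy-4-(6-methoxy-1H-indol-3-yl)phenyl]-1H-indole | COc1ccc2c(c1)[nH]cc2-c1c(OC)c(OC)c(-c2c[nH]c3ccc(OCc4ccccc4)cc23)c(OC)c1OC | intermediate
14 | 3-[2,3,5,6-tetramethoxy-4-(6-methoxy-1H-indol-3-yl)phenyl]-1H-indol-5-ol | COc1ccc2c(-c3c(OC)c(OC)c(-c4c[nH]c5ccc(O)cc45)c(OC)c3OC)c[nH]c2c1 | target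

**Step count and risks**
Total steps: 8. Longest linear sequence: 7 (steps 1, 2, 4, 5, 6, 7, 8).

Most likely to fail:

1. Step 6. Carbopalladation may take the opposite orientation, with palladium next to the di-ortho-methoxy ring C, or insertion of the crowded alkyne may be so slow that the arylpalladium is diverted to reduction or homocoupling. The fallback sets out from bromide 7 and replaces the annulation by a second biaryl coupling. Commercial 6-methoxyindole would be iodinated and tosylated as in step 1 (I2, KOH, DMF; then TsCl), passing through 3-iodo-6-methoxy-1H-indole F1 without isolation, to give 3-iodo-6-methoxy-1-tosylindole F2. Borylation as in step 2 would give 6-methoxy-3-(4,4,5,5-tetramethyl-1,3,2-dioxaborolan-2-yl)-1-tosylindole F3. Suzuki–Miyaura coupling of F3 with 7 (Pd(OAc)2, SPhos, K3PO4, toluene/H2O, 90 °C) would give 5-benzyloxy-3-[2,3,5,6-tetramethoxy-4-(6-methoxy-1-tosylindol-3-yl)phenyl]-1-tosylindole F4. TBAF in THF at 65 °C would then remove both tosyl groups, and the route is rejoined at 13.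

2. Step 4. Over-coupling at the second C–Br bond and protodeboronation of the boronate may compete with slow transmetalation at the hindered centre. The fallback sets out from dibromide 6 and differentiates the two halogens instead of relying on stoichiometry. Single bromine–lithium exchange (n-BuLi, 1.0 equiv, THF, −78 °C) and an I2 quench would give 1-bromo-4-iodo-2,3,5,6-tetramethoxybenzene F5. Iodide-selective Suzuki–Miyaura coupling with boronate 4 (PdCl2(dppf), K3PO4, dioxane/H2O, 60 °C) would return to the route at 7.

3. Step 5. Oxidative addition into the electron-rich, doubly ortho-substituted C–Br bond may be slow, letting copper-mediated homocoupling consume the acetylene. The fallback sets out from 5 and installs the alkyne before the biaryl bond, on a more reactive halide. Diiodination (NIS, catalytic TFA, MeCN, rt) would give 1,4-diiodo-2,3,5,6-tetramethoxybenzene F6. Mono-Sonogashira coupling of excess F6 with 8 (Pd(PPh3)2Cl2, CuI, Et3N, THF, rt) would give triethyl[(4-iodo-2,3,5,6-tetramethoxyphenyl)ethynyl]silane F7. Suzuki–Miyaura coupling of F7 with boronate 4 (Pd(OAc)2, SPhos, K3PO4, toluene/H2O, 80 °C) would return to the route at 9.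

**Further compounds**
F1 | step 6 | 3-iodo-6-methoxy-1H-indole (not isolated) | COc1ccc2c(I)c[nH]c2c1
F2 | step 6 | 3-iodo-6-methoxy-1-tosylindole | COc1ccc2c(I)cn(S(=O)(=O)c3ccc(C)cc3)c2c1
F3 | step 6 | 6-methoxy-3-(4,4,5,5-tetramethyl-1,3,2-dioxaborolan-2-yl)-1-tosylindole | COc1ccc2c(B3OC(C)(C)C(C)(C)O3)cn(S(=O)(=O)c3ccc(C)cc3)c2c1
F4 | step 6 | 5-benzyloxy-3-[2,3,5,6-tetramethoxy-4-(6-methoxy-1-tosylindol-3-yl)phenyl]-1-tosylindole | COc1ccc2c(c1)n(S(=O)(=O)c1ccc(C)cc1)cc2-c1c(OC)c(OC)c(-c2cn(S(=O)(=O)c3ccc(C)cc3)c3ccc(OCc4ccccc4)cc23)c(OC)c1OC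
F5 | step 4 | 1-bromo-4-iodo-2,3,5,6-tetramethoxybenzene | COc1c(Br)c(OC)c(OC)c(I)c1OC
F6 | step 5 | 1,4-diiodo-2,3,5,6-tetramethoxybenzene | COc1c(I)c(OC)c(OC)c(I)c1OC
F7 | step 5 | triethyl[(4-iodo-2,3,5,6-tetramethoxyphenyl)ethynyl]silane | CC[Si](CC)(CC)C#Cc1c(OC)c(OC)c(I)c(OC)c1OC
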